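**Plan**

- Retrosynthetic cuts, last made first: the O7''–S bond of the sulfate and the benzyl ethers; then O1–C8a and C4–C4a of ring C (aryne annulation); then C2–C3 (aldol); then C3–C8'' (Claisen shift on apigenin).
- Enabling feature: ring C is fused to ring A through the adjacent carbons C8a (bound to O1) and C4a (bound to C4), and C4a lies next to the C5 oxygen. This is the polarity of a 3-alkoxyaryne, whose remote carbon takes an oxygen nucleophile while the carbon beside the alkoxy group becomes the anion that is acylated.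
- Forward order: apigenin supplies the whole flavone; a Claisen shift and alkene cleavage place the C3–C4 two-carbon unit on C8''; the aldol adds C2 and ring B; the aryne annulation brings ring A and closes ring C, the only ring made.
- Stereochemistry: C2 (R) and C3 (S) come from one magnesium-catalysed anti-aldol controlled by (R)-4-benzyloxazolidin-2-one; the ring closure touches neither centre, and trans is also the thermodynamic arrangement.
- Protection: benzyl on every phenol that ends free; methoxymethyl on O7'', because an O-allyl group could not be distinguished from the C-allyl group in the alkene cleavage, and so that O7'' alone is unmasked and sulfated before hydrogenolysis.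

Key step: step 12

Remark: unprimed locants refer to the flavanone, double-primed locants to the flavone unit.
Assumption: the target is taken as the free hydrogen sulfate as drawn; it is carried as the sodium salt and protonated only in the last operation.
Assumption: 3,5-bis(benzyloxy)phenol and (R)-4-benzyloxazolidin-2-one are taken as commercial materials.

**Route**

Step 1
Reactants: 1 apigenin; 2 allyl bromide
Product: 3 7-(allyloxy)-5-hydroxy-2-(4-hydroxyphenyl)-4H-chromen-4-one
Conditions: allyl bromide (1.05 equiv), K2CO3 (1.1 equiv), DMF, 0 °C to rt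
Reagents that add atoms: allyl bromide (2), C=CCBr
Why: Williamson etherification in which the 7-OH, the most acidic phenol of apigenin (vinylogous acid through the C4 carbonyl), should be alkylated first, while the less acidic 4'-OH and the hydrogen-bonded 5-OH stay largely untouched with one equivalent of halide and base.

Step 2
Reactants: 3 7-(allyloxy)-5-hydroxy-2-(4-hydroxyphenyl)-4H-chromen-4-one
Product: 4 7-(allyloxy)-5-(benzyloxy)-2-[4-(benzyloxy)phenyl]-4H-chromen-4-one
Conditions: BnBr (3 equiv), K2CO3 (4 equiv), DMF, 70 °C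
Reagents that add atoms: benzyl bromide, BrCc1ccccc1
Why: Williamson etherification under forcing conditions, which should benzylate the 4'-OH readily and the chelated 5-OH on heating in DMF.

Step 3
Reactants: 4 7-(allyloxy)-5-(benzyloxy)-2-[4-(benzyloxy)phenyl]-4H-chromen-4-one
Product: 5 8-allyl-5-(benzyloxy)-2-[4-(benzyloxy)phenyl]-7-hydroxy-4H-chromen-4-one
Conditions: N,N-diethylaniline, 200 °C, sealed tube, argon
Reagents that add atoms: none
Why: aromatic Claisen rearrangement ([3,3] shift then tautomerisation), which in 7-allyloxychromones is expected to go mainly to C8 because the C7–C8 bond has the higher double-bond character, with any C6 isomer removed by chromatography.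

Step 4
Reactants: 5 8-allyl-5-(benzyloxy)-2-[4-(benzyloxy)phenyl]-7-hydroxy-4H-chromen-4-one
Product: 6 8-allyl-5-(benzyloxy)-2-[4-(benzyloxy)phenyl]-7-(methoxymethoxy)-4H-chromen-4-one
Conditions: MOMCl (1.5 equiv), iPr2NEt (2 equiv), CH2Cl2, 0 °C to rt
Reagents that add atoms: chloromethyl methyl ether, COCCl
Why: O-alkylation of the acidic 7-phenol gives a methoxymethyl acetal that should survive the alkene cleavage, the aldol and the fluoride step and can later be removed with acid while all benzyl ethers stay.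

Step 5
Reactants: 6 8-allyl-5-(benzyloxy)-2-[4-(benzyloxy)phenyl]-7-(methoxymethoxy)-4H-chromen-4-one
Product: 9 2-{5-(benzyloxy)-2-[4-(benzyloxy)phenyl]-7-(methoxymethoxy)-4-oxo-4H-chromen-8-yl}acetic acid, via diol 7 (not isolated), via arylacetaldehyde 8 (not isolated)
Conditions: OsO4 (2 mol%), NaIO4 (4 equiv), 2,6-lutidine (2 equiv), 1,4-dioxane/H2O 3:1, rt; extract; then NaClO2 (3 equiv), NaH2PO4 (3 equiv), 2-methyl-2-butene (10 equiv), t-BuOH/THF/H2O, 0 °C to rt
Reagents that add atoms: osmium tetroxide, O=[Os](=O)(=O)=O (oxygen of the diol, restored by sodium periodate, [Na+].[O-]I(=O)(=O)=O); sodium chlorite, [Na+].[O-]Cl=O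
Why: Lemieux–Johnson cleavage of the terminal alkene (the electron-poor chromone C2–C3 bond should react far more slowly) followed by Pinnick oxidation of the crude aldehyde, with 2-methyl-2-butene trapping HOCl so that the electron-rich rings are not chlorinated.

Step 6
Reactants: 9 2-{5-(benzyloxy)-2-[4-(benzyloxy)phenyl]-7-(methoxymethoxy)-4-oxo-4H-chromen-8-yl}acetic acid; 10 (R)-4-benzyloxazolidin-2-one
Product: 12 (R)-4-benzyl-3-(2-{5-(benzyloxy)-2-[4-(benzyloxy)phenyl]-7-(methoxymethoxy)-4-oxo-4H-chromen-8-yl}acetyl)oxazolidin-2-one, via mixed pivalic anhydride 11 (not isolated)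
Conditions: PivCl (1.1 equiv), Et3N (2.5 equiv), THF, −20 °C; then LiCl (1.2 equiv), 10 (1.1 equiv), −20 °C to rt
Reagents that add atoms: pivaloyl chloride, CC(C)(C)C(=O)Cl (acyl group of intermediate 11 only, lost again as pivalate)
Why: mixed-anhydride activation and N-acylation of the oxazolidinone under the mild LiCl/Et3N protocol, in which the nucleophile should attack the less hindered arylacetyl carbonyl of the anhydride.

Step 7
Reactants: 12 (R)-4-benzyl-3-(2-{5-(benzyloxy)-2-[4-(benzyloxy)phenyl]-7-(methoxymethoxy)-4-oxo-4H-chromen-8-yl}acetyl)oxazolidin-2-one; 13 4-(benzyloxy)benzaldehyde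
Product: 15 (R)-4-benzyl-3-[(2S,3R)-3-[4-(benzyloxy)phenyl]-2-{5-(benzyloxy)-2-[4-(benzyloxy)phenyl]-7-(methoxymethoxy)-4-oxo-4H-chromen-8-yl}-3-hydroxypropanoyl]oxazolidin-2-one, via trimethylsilyl ether 14 (not isolated)
Conditions: MgCl2 (0.2 equiv), Et3N (2 equiv), TMSCl (1.5 equiv), 13 (1.2 equiv), EtOAc, rt; then 1 M HCl/THF 1:5, 0 °C
Reagents that add atoms: chlorotrimethylsilane, C[Si](C)(C)Cl (silyl group of intermediate 14 only, removed in the work-up)
Why: magnesium-halide-catalysed anti-aldol of an N-acyloxazolidinone, in which soft enolisation gives the chelated Z magnesium enolate, aldehyde 13 adds to the face away from the (R)-benzyl group through a boat-like arrangement that sets the acyl C2 as S and C3 as R (anti), and silylation of the aldolate by TMSCl blocks retro-aldol before mild acid frees the alcohol.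

Step 8
Reactants: 15 (R)-4-benzyl-3-[(2S,3R)-3-[4-(benzyloxy)phenyl]-2-{5-(benzyloxy)-2-[4-(benzyloxy)phenyl]-7-(methoxymethoxy)-4-oxo-4H-chromen-8-yl}-3-hydroxypropanoyl]oxazolidin-2-one
Product: 16 methyl (2S,3R)-3-[4-(benzyloxy)phenyl]-2-{5-(benzyloxy)-2-[4-(benzyloxy)phenyl]-7-(methoxymethoxy)-4-oxo-4H-chromen-8-yl}-3-hydroxypropanoate
Conditions: MeMgBr (3 equiv) added to MeOH at 0 °C (gives MeOMgBr); then 15 in CH2Cl2, 0 °C; cold 1 M HCl quench
Reagents that add atoms: methanol, CO (delivered as MeOMgBr)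
Why: transesterification with MeOMgBr, the usual mild cleavage of oxazolidinone aldol adducts, in which magnesium chelation of the β-hydroxy imide should steer methoxide to the exocyclic carbonyl and hold back retro-aldol and α-epimerisation at 0 °C, with the auxiliary recovered.

Step 9
Reactants: 16 methyl (2S,3R)-3-[4-(benzyloxy)phenyl]-2-{5-(benzyloxy)-2-[4-(benzyloxy)phenyl]-7-(methoxymethoxy)-4-oxo-4H-chromen-8-yl}-3-hydroxypropanoate
Product: 17 methyl (2S,3R)-3-[4-(benzyloxy)phenyl]-2-{5-(benzyloxy)-2-[4-(benzyloxy)phenyl]-7-(methoxymethoxy)-4-oxo-4H-chromen-8-yl}-3-[(trimethylsilyl)oxy]propanoate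
Conditions: TMSCl (1.5 equiv), imidazole (2 equiv), CH2Cl2, 0 °C; used without chromatography
Reagents that add atoms: chlorotrimethylsilane, C[Si](C)(C)Cl
Why: silylation of the secondary alcohol turns the hydroxyl into a latent alkoxide that fluoride can unmask with no O–H proton left in the medium, which matters because a neutral alcohol would add to the aryne and protonate the aryl carbon at once; no stereocentre is touched.

Step 10
Reactants: 18 3,5-bis(benzyloxy)phenol
Product: 19 3,5-bis(benzyloxy)-2-bromophenol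
Conditions: NBS (1.0 equiv), CH2Cl2, −78 to −40 °C
Reagents that add atoms: N-bromosuccinimide, O=C1CCC(=O)N1Br
Why: electrophilic aromatic bromination of a phloroglucinol-type ring at low temperature, which should be directed ortho to the free hydroxyl by hydrogen-bonded delivery of bromine and so fall between OH and OBn.

Step 11
Reactants: 19 3,5-bis(benzyloxy)-2-bromophenol
Product: 22 3,5-bis(benzyloxy)-2-(trimethylsilyl)phenyl trifluoromethanesulfonate, via aryl trimethylsilyl ether 20 (not isolated), via lithium silylphenolate 21 (not isolated)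
Conditions: HMDS (1.5 equiv), THF, 65 °C, then evaporate; n-BuLi (1.1 equiv), THF, −100 °C; Tf2O (1.2 equiv), −100 to −78 °C
Reagents that add atoms: hexamethyldisilazane, C[Si](C)(C)N[Si](C)(C)C; trifluoromethanesulfonic anhydride, O=S(=O)(OS(=O)(=O)C(F)(F)F)C(F)(F)F; n-butyllithium, [Li]CCCC (lithium of intermediate 21 only)
Why: one-pot O-silylation, bromine–lithium exchange, 1,3 oxygen-to-carbon silyl shift (retro-Brook rearrangement) and triflation of the resulting phenolate, the standard entry to ortho-silylaryl triflates, with the exchange at −100 °C expected to outrun benzylic deprotonation.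

Step 12
Reactants: 17 methyl (2S,3R)-3-[4-(benzyloxy)phenyl]-2-{5-(benzyloxy)-2-[4-(benzyloxy)phenyl]-7-(methoxymethoxy)-4-oxo-4H-chromen-8-yl}-3-[(trimethylsilyl)oxy]propanoate; 22 3,5-bis(benzyloxy)-2-(trimethylsilyl)phenyl trifluoromethanesulfonate
Product: 25 (2R,3S)-5,7-bis(benzyloxy)-2-[4-(benzyloxy)phenyl]-3-{5-(benzyloxy)-2-[4-(benzyloxy)phenyl]-7-(methoxymethoxy)-4-oxo-4H-chromen-8-yl}chroman-4-one, via cesium alkoxide 23 (not isolated), via 3,5-bis(benzyloxy)benzyne 24 (not isolated)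
Conditions: 22 (2.0 equiv), CsF (5 equiv), 18-crown-6 (0.5 equiv), THF, rt to 40 °C; water quench
Reagents that add atoms: cesium fluoride, [Cs+].[F-] (cesium of intermediate 23 only)
Why: Proposed new method: fluoride takes the silicon of 22 and triflate leaves to give aryne 24, while fluoride (and then the released methoxide) removes the O-silyl group of 17 to give alkoxide 23 with no O–H present; 23 adds to the aryne carbon remote from the C5 benzyloxy group (future C8a), and the aryl anion formed at C4a, next to that oxygen, attacks the methyl ester and expels methoxide. The closest known reactions are the fluoride-induced aryne annulation of ortho-hydroxybenzoates to xanthones, the aryne acyl-alkylation of β-keto esters and the insertion of arynes into O–H bonds of alcohols. Ring C closes by a 6-exo-trig acyl substitution, O1–C8a forming first and C4–C4a second. No stereocentre is created: C2 and C3 come unchanged from the aldol, no bond to either is made or broken, the anti ester maps directly onto the trans (2R,3S) flavanone, and any C3 epimer should relax to trans. The step needs regioselective addition to the unsymmetrical aryne, which the inductive distortion by the C5 alkoxy group should secure, and acyl trapping faster than protonation, proton transfer from C3 or retro-aldol, which the proton-free latent alkoxide, its low stationary concentration and the short six-membered path to the ester carbonyl are meant to secure.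

Step 13
Reactants: 25 (2R,3S)-5,7-bis(benzyloxy)-2-[4-(benzyloxy)phenyl]-3-{5-(benzyloxy)-2-[4-(benzyloxy)phenyl]-7-(methoxymethoxy)-4-oxo-4H-chromen-8-yl}chroman-4-one
Product: 26 (2R,3S)-5,7-bis(benzyloxy)-2-[4-(benzyloxy)phenyl]-3-{5-(benzyloxy)-2-[4-(benzyloxy)phenyl]-7-hydroxy-4-oxo-4H-chromen-8-yl}chroman-4-one
Conditions: 3 M aq. HCl/MeOH/THF 1:4:4, rt to 40 °C
Reagents that add atoms: none
Why: acid-catalysed acetal cleavage (transacetalisation to dimethoxymethane) should remove the methoxymethyl group while the aryl benzyl ethers and the acid-stable trans flavanone are unaffected.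

Step 14
Reactants: 26 (2R,3S)-5,7-bis(benzyloxy)-2-[4-(benzyloxy)phenyl]-3-{5-(benzyloxy)-2-[4-(benzyloxy)phenyl]-7-hydroxy-4-oxo-4H-chromen-8-yl}chroman-4-one
Product: 27 sodium 5-(benzyloxy)-2-[4-(benzyloxy)phenyl]-8-{(2R,3S)-5,7-bis(benzyloxy)-2-[4-(benzyloxy)phenyl]-4-oxochroman-3-yl}-4-oxo-4H-chromen-7-yl sulfate
Conditions: SO3·pyridine (5 equiv), pyridine, rt; then aq. NaHCO3; Sephadex LH-20
Reagents that add atoms: sulfur trioxide–pyridine complex, [O-]S(=O)(=O)[n+]1ccccc1; sodium hydrogen carbonate, [Na+].OC([O-])=O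
Why: O-sulfation of the only free phenol with the SO3·pyridine complex, the usual reagent for aryl sulfate monoesters, followed by exchange to the sodium salt, at room temperature so that the weak base does not open ring C.

Step 15
Reactants: 27 sodium 5-(benzyloxy)-2-[4-(benzyloxy)phenyl]-8-{(2R,3S)-5,7-bis(benzyloxy)-2-[4-(benzyloxy)phenyl]-4-oxochroman-3-yl}-4-oxo-4H-chromen-7-yl sulfate
Product: 29 5-hydroxy-2-(4-hydroxyphenyl)-8-[(2R,3S)-5,7-dihydroxy-2-(4-hydroxyphenyl)-4-oxochroman-3-yl]-4-oxo-4H-chromen-7-yl hydrogen sulfate, via sodium sulfate salt 28 (not isolated)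
Conditions: H2 (1 atm), 10% Pd/C, THF/MeOH 1:1, rt; filter; then HCl (1.0 equiv, 0.1 M in MeOH), 0 °C; Sephadex LH-20 (MeOH), kept cold
Reagents that add atoms: none
Why: hydrogenolysis of the five benzyl ethers over palladium on carbon, to which the aryl sulfate, the chromone double bond and the flavanone should be inert under these mild conditions, followed by stoichiometric protonation of the sulfate salt.

**Compound list**

1 | apigenin | O=c1cc(-c2ccc(O)cc2)oc2cc(O)cc(O)c12 | starting material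
2 | allyl bromide | C=CCBr | starting material
3 | 7-(allyloxy)-5-hydroxy-2-(4-hydroxyphenyl)-4H-chromen-4-one | O=c1cc(-c2ccc(O)cc2)oc2cc(OCC=C)cc(O)c12 | intermediate
4 | 7-(allyloxy)-5-(benzyloxy)-2-[4-(benzyloxy)phenyl]-4H-chromen-4-one | O=c1cc(-c2ccc(OCc3ccccc3)cc2)oc2cc(OCC=C)cc(OCc3ccccc3)c12 | intermediate
5 | 8-allyl-5-(benzyloxy)-2-[4-(benzyloxy)phenyl]-7-hydroxy-4H-chromen-4-one | O=c1cc(-c2ccc(OCc3ccccc3)cc2)oc2c(CC=C)c(O)cc(OCc3ccccc3)c12 | intermediate
6 | 8-allyl-5-(benzyloxy)-2-[4-(benzyloxy)phenyl]-7-(methoxymethoxy)-4H-chromen-4-one | O=c1cc(-c2ccc(OCc3ccccc3)cc2)oc2c(CC=C)c(OCOC)cc(OCc3ccccc3)c12 | intermediate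
7 | 5-(benzyloxy)-2-[4-(benzyloxy)phenyl]-8-(2,3-dihydroxypropyl)-7-(methoxymethoxy)-4H-chromen-4-one (either configuration at the carbinol; not isolated) | O=c1cc(-c2ccc(OCc3ccccc3)cc2)oc2c(CC(O)CO)c(OCOC)cc(OCc3ccccc3)c12 | intermediate
8 | 2-{5-(benzyloxy)-2-[4-(benzyloxy)phenyl]-7-(methoxymethoxy)-4-oxo-4H-chromen-8-yl}acetaldehyde (not isolated) | O=c1cc(-c2ccc(OCc3ccccc3)cc2)oc2c(CC=O)c(OCOC)cc(OCc3ccccc3)c12 | intermediate
9 | 2-{5-(benzyloxy)-2-[4-(benzyloxy)phenyl]-7-(methoxymethoxy)-4-oxo-4H-chromen-8-yl}acetic acid | O=c1cc(-c2ccc(OCc3ccccc3)cc2)oc2c(CC(=O)O)c(OCOC)cc(OCc3ccccc3)c12 | intermediate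
10 | (R)-4-benzyloxazolidin-2-one | O=C1N[C@H](Cc2ccccc2)CO1 | starting material
11 | 2-{5-(benzyloxy)-2-[4-(benzyloxy)phenyl]-7-(methoxymethoxy)-4-oxo-4H-chromen-8-yl}acetic pivalic anhydride (not isolated) | CC(C)(C)C(=O)OC(=O)Cc1c(OCOC)cc(OCc2ccccc2)c2c(=O)cc(-c3ccc(OCc4ccccc4)cc3)oc12 | intermediate
12 | (R)-4-benzyl-3-(2-{5-(benzyloxy)-2-[4-(benzyloxy)phenyl]-7-(methoxymethoxy)-4-oxo-4H-chromen-8-yl}acetyl)oxazolidin-2-one | O=C1OC[C@@H](Cc2ccccc2)N1C(=O)Cc1c(OCOC)cc(OCc2ccccc2)c2c(=O)cc(-c3ccc(OCc4ccccc4)cc3)oc12 | intermediate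
13 | 4-(benzyloxy)benzaldehyde | O=Cc1ccc(OCc2ccccc2)cc1 | starting material
14 | (R)-4-benzyl-3-[(2S,3R)-3-[4-(benzyloxy)phenyl]-2-{5-(benzyloxy)-2-[4-(benzyloxy)phenyl]-7-(methoxymethoxy)-4-oxo-4H-chromen-8-yl}-3-[(trimethylsilyl)oxy]propanoyl]oxazolidin-2-one (not isolated) | C[Si](C)(C)O[C@@H](c1ccc(OCc2ccccc2)cc1)[C@@H](C(=O)N1C(=O)OC[C@H]1Cc1ccccc1)c1c(OCOC)cc(OCc2ccccc2)c2c(=O)cc(-c3ccc(OCc4ccccc4)cc3)oc12 | intermediate
15 | (R)-4-benzyl-3-[(2S,3R)-3-[4-(benzyloxy)phenyl]-2-{5-(benzyloxy)-2-[4-(benzyloxy)phenyl]-7-(methoxymethoxy)-4-oxo-4H-chromen-8-yl}-3-hydroxypropanoyl]oxazolidin-2-one | O[C@@H](c1ccc(OCc2ccccc2)cc1)[C@@H](C(=O)N1C(=O)OC[C@H]1Cc1ccccc1)c1c(OCOC)cc(OCc2ccccc2)c2c(=O)cc(-c3ccc(OCc4ccccc4)cc3)oc12 | intermediate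
16 | methyl (2S,3R)-3-[4-(benzyloxy)phenyl]-2-{5-(benzyloxy)-2-[4-(benzyloxy)phenyl]-7-(methoxymethoxy)-4-oxo-4H-chromen-8-yl}-3-hydroxypropanoate | O[C@@H](c1ccc(OCc2ccccc2)cc1)[C@@H](C(=O)OC)c1c(OCOC)cc(OCc2ccccc2)c2c(=O)cc(-c3ccc(OCc4ccccc4)cc3)oc12 | intermediate
17 | methyl (2S,3R)-3-[4-(benzyloxy)phenyl]-2-{5-(benzyloxy)-2-[4-(benzyloxy)phenyl]-7-(methoxymethoxy)-4-oxo-4H-chromen-8-yl}-3-[(trimethylsilyl)oxy]propanoate | C[Si](C)(C)O[C@@H](c1ccc(OCc2ccccc2)cc1)[C@@H](C(=O)OC)c1c(OCOC)cc(OCc2ccccc2)c2c(=O)cc(-c3ccc(OCc4ccccc4)cc3)oc12 | intermediate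
18 | 3,5-bis(benzyloxy)phenol | Oc1cc(OCc2ccccc2)cc(OCc2ccccc2)c1 | starting material
19 | 3,5-bis(benzyloxy)-2-bromophenol | Oc1cc(OCc2ccccc2)cc(OCc2ccccc2)c1Br | intermediate
20 | [3,5-bis(benzyloxy)-2-bromophenoxy]trimethylsilane (not isolated) | C[Si](C)(C)Oc1cc(OCc2ccccc2)cc(OCc2ccccc2)c1Br | intermediate
21 | lithium 3,5-bis(benzyloxy)-2-(trimethylsilyl)phenolate (not isolated) | [Li+].[O-]c1cc(OCc2ccccc2)cc(OCc2ccccc2)c1[Si](C)(C)C | intermediate
22 | 3,5-bis(benzyloxy)-2-(trimethylsilyl)phenyl trifluoromethanesulfonate | C[Si](C)(C)c1c(OCc2ccccc2)cc(OCc2ccccc2)cc1OS(=O)(=O)C(F)(F)F | intermediate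
23 | cesium (1R,2S)-1-[4-(benzyloxy)phenyl]-2-{5-(benzyloxy)-2-[4-(benzyloxy)phenyl]-7-(methoxymethoxy)-4-oxo-4H-chromen-8-yl}-3-methoxy-3-oxopropan-1-olate, the alkoxide of 16 (not isolated) | [Cs+].[O-][C@@H](c1ccc(OCc2ccccc2)cc1)[C@@H](C(=O)OC)c1c(OCOC)cc(OCc2ccccc2)c2c(=O)cc(-c3ccc(OCc4ccccc4)cc3)oc12 | intermediate
24 | 3,5-bis(benzyloxy)benzyne (not isolated) | C1#CC(OCc2ccccc2)=CC(OCc2ccccc2)=C1 | intermediate
25 | (2R,3S)-5,7-bis(benzyloxy)-2-[4-(benzyloxy)phenyl]-3-{5-(benzyloxy)-2-[4-(benzyloxy)phenyl]-7-(methoxymethoxy)-4-oxo-4H-chromen-8-yl}chroman-4-one | O=C1c2c(OCc3ccccc3)cc(OCc3ccccc3)cc2O[C@@H](c2ccc(OCc3ccccc3)cc2)[C@@H]1c1c(OCOC)cc(OCc2ccccc2)c2c(=O)cc(-c3ccc(OCc4ccccc4)cc3)oc12 | intermediate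
26 | (2R,3S)-5,7-bis(benzyloxy)-2-[4-(benzyloxy)phenyl]-3-{5-(benzyloxy)-2-[4-(benzyloxy)phenyl]-7-hydroxy-4-oxo-4H-chromen-8-yl}chroman-4-one | O=C1c2c(OCc3ccccc3)cc(OCc3ccccc3)cc2O[C@@H](c2ccc(OCc3ccccc3)cc2)[C@@H]1c1c(O)cc(OCc2ccccc2)c2c(=O)cc(-c3ccc(OCc4ccccc4)cc3)oc12 | intermediate
27 | sodium 5-(benzyloxy)-2-[4-(benzyloxy)phenyl]-8-{(2R,3S)-5,7-bis(benzyloxy)-2-[4-(benzyloxy)phenyl]-4-oxochroman-3-yl}-4-oxo-4H-chromen-7-yl sulfate | [Na+].O=C1c2c(OCc3ccccc3)cc(OCc3ccccc3)cc2O[C@@H](c2ccc(OCc3ccccc3)cc2)[C@@H]1c1c(OS(=O)(=O)[O-])cc(OCc2ccccc2)c2c(=O)cc(-c3ccc(OCc4ccccc4)cc3)oc12 | intermediate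
28 | sodium 5-hydroxy-2-(4-hydroxyphenyl)-8-[(2R,3S)-5,7-dihydroxy-2-(4-hydroxyphenyl)-4-oxochroman-3-yl]-4-oxo-4H-chromen-7-yl sulfate (not isolated) | [Na+].O=C1c2c(O)cc(O)cc2O[C@@H](c2ccc(O)cc2)[C@@H]1c1c(OS(=O)(=O)[O-])cc(O)c2c(=O)cc(-c3ccc(O)cc3)oc12 | intermediate
29 | 5-hydroxy-2-(4-hydroxyphenyl)-8-[(2R,3S)-5,7-dihydroxy-2-(4-hydroxyphenyl)-4-oxochroman-3-yl]-4-oxo-4H-chromen-7-yl hydrogen sulfate (CNP0271389.1) | O=C1c2c(O)cc(O)cc2O[C@@H](c2ccc(O)cc2)[C@@H]1c1c(OS(=O)(=O)O)cc(O)c2c(=O)cc(-c3ccc(O)cc3)oc12 | target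

**Step count and risks**

Total steps: 15. Longest linear sequence: 13 steps (steps 1–9 and 12–15, from apigenin); the aryne precursor takes 2 steps (10 and 11).

Steps most likely to fail:

1. Step 12 (new method). The C4a aryl anion may be protonated before it reaches the ester, the alkoxide may fragment by retro-aldol, or proton transfer from C3 may be followed by β-elimination of the aryloxide. Fallback (sets out from 16 and 22, returns at 25): the ring is closed in two known operations instead of one. Hydroxy ester 16 is treated with 22 and CsF in MeCN at rt, where the neutral alcohol adds to the aryne and the aryl carbon is protonated at once (aryne insertion into an O–H bond). This should give methyl (2S,3R)-3-[3,5-bis(benzyloxy)phenoxy]-3-[4-(benzyloxy)phenyl]-2-{5-(benzyloxy)-2-[4-(benzyloxy)phenyl]-7-(methoxymethoxy)-4-oxo-4H-chromen-8-yl}propanoate F1 with the carbinol configuration retained. Hydrolysis with Me3SnOH in 1,2-dichloroethane at 70 °C, chosen to avoid the elimination that hydroxide would invite, should give the aryloxy acid F2. Trifluoroacetic anhydride in CH2Cl2 at 0 °C converts F2 into the mixed trifluoroacetic anhydride F3, which should undergo intramolecular Friedel–Crafts acylation on the electron-rich ring, ortho to the ether oxygen (both ortho positions are equivalent), to give 25. Loss of the methoxymethyl group under these acidic conditions would be harmless, since step 13 removes it.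

2. Step 7. The hindered, chelating substrate may convert incompletely, facial or anti selectivity may erode, or the adduct may revert by retro-aldol before it is silylated. Fallback (sets out from 12 and 13, returns at 15): the catalytic magnesium enolate is replaced by a stoichiometric, preformed boron enolate reacting through an open transition state. Imide 12 is enolised with Bu2BOTf and iPr2NEt in CH2Cl2 (−78 to 0 °C) to the dibutylboron Z enolate F4. This is added at −78 °C to aldehyde 13 precomplexed with Et2AlCl. The Lewis-acid-bound aldehyde cannot coordinate boron, so it should attack the oxazolidinone-chelated enolate on the face away from the benzyl group in an open, anti-selective arrangement and give the same (2S,3R) adduct 15.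

3. Step 3. The allyl group may migrate to C6 instead of C8, or a benzyl group may shift thermally at 200 °C. Fallback (sets out from 1, returns at 6): the C8''–carbon bond is made by cross-coupling instead of a sigmatropic shift. Apigenin 1 is protected at its most acidic 7-OH with MOMCl and iPr2NEt to give 5-hydroxy-2-(4-hydroxyphenyl)-7-(methoxymethoxy)-4H-chromen-4-one F5. Benzylation (BnBr, K2CO3, DMF, 70 °C) gives 5-(benzyloxy)-2-[4-(benzyloxy)phenyl]-7-(methoxymethoxy)-4H-chromen-4-one F6. Iodination with N-iodosuccinimide in DMF at rt, which in fully O-alkylated 5,7-dioxygenated flavones goes to C8, gives 5-(benzyloxy)-2-[4-(benzyloxy)phenyl]-8-iodo-7-(methoxymethoxy)-4H-chromen-4-one F7. Stille allylation (allyltributylstannane, Pd(PPh3)4, DMF, 90 °C) then gives 6.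

**Further compounds**

F1 | step 12 | methyl (2S,3R)-3-[3,5-bis(benzyloxy)phenoxy]-3-[4-(benzyloxy)phenyl]-2-{5-(benzyloxy)-2-[4-(benzyloxy)phenyl]-7-(methoxymethoxy)-4-oxo-4H-chromen-8-yl}propanoate | O(c1cc(OCc2ccccc2)cc(OCc2ccccc2)c1)[C@@H](c1ccc(OCc2ccccc2)cc1)[C@@H](C(=O)OC)c1c(OCOC)cc(OCc2ccccc2)c2c(=O)cc(-c3ccc(OCc4ccccc4)cc3)oc12
F2 | step 12 | (2S,3R)-3-[3,5-bis(benzyloxy)phenoxy]-3-[4-(benzyloxy)phenyl]-2-{5-(benzyloxy)-2-[4-(benzyloxy)phenyl]-7-(methoxymethoxy)-4-oxo-4H-chromen-8-yl}propanoic acid | O(c1cc(OCc2ccccc2)cc(OCc2ccccc2)c1)[C@@H](c1ccc(OCc2ccccc2)cc1)[C@@H](C(=O)O)c1c(OCOC)cc(OCc2ccccc2)c2c(=O)cc(-c3ccc(OCc4ccccc4)cc3)oc12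
F3 | step 12 | (2S,3R)-3-[3,5-bis(benzyloxy)phenoxy]-3-[4-(benzyloxy)phenyl]-2-{5-(benzyloxy)-2-[4-(benzyloxy)phenyl]-7-(methoxymethoxy)-4-oxo-4H-chromen-8-yl}propanoic trifluoroacetic anhydride | O(c1cc(OCc2ccccc2)cc(OCc2ccccc2)c1)[C@@H](c1ccc(OCc2ccccc2)cc1)[C@@H](C(=O)OC(=O)C(F)(F)F)c1c(OCOC)cc(OCc2ccccc2)c2c(=O)cc(-c3ccc(OCc4ccccc4)cc3)oc12
F4 | step 7 | dibutylboron Z enolate of 12, (R)-4-benzyl-3-[(Z)-1-[(dibutylboranyl)oxy]-2-{5-(benzyloxy)-2-[4-(benzyloxy)phenyl]-7-(methoxymethoxy)-4-oxo-4H-chromen-8-yl}vinyl]oxazolidin-2-one | CCCCB(CCCC)O/C(=C\c1c(OCOC)cc(OCc2ccccc2)c2c(=O)cc(-c3ccc(OCc4ccccc4)cc3)oc12)N1C(=O)OC[C@H]1Cc1ccccc1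
F5 | step 3 | 5-hydroxy-2-(4-hydroxyphenyl)-7-(methoxymethoxy)-4H-chromen-4-one | O=c1cc(-c2ccc(O)cc2)oc2cc(OCOC)cc(O)c12
F6 | step 3 | 5-(benzyloxy)-2-[4-(benzyloxy)phenyl]-7-(methoxymethoxy)-4H-chromen-4-one | O=c1cc(-c2ccc(OCc3ccccc3)cc2)oc2cc(OCOC)cc(OCc3ccccc3)c12
F7 | step 3 | 5-(benzyloxy)-2-[4-(benzyloxy)phenyl]-8-iodo-7-(methoxymethoxy)-4H-chromen-4-one | O=c1cc(-c2ccc(OCc3ccccc3)cc2)oc2c(I)c(OCOC)cc(OCc3ccccc3)c12
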